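I counted everything as a fraction of the substrate charged, and the coupling partner in equivalents of that charge.

| setting | ochre | violet |
|---|---|---|
| substrate | 0.050 M | 0.050 M |
| coupling partner | 2.00 equiv (fed, over 6.0 s) | 2.00 equiv (fed, over 6.0 s) |
| temperature | −20 °C | 5 °C |
| time | 3.0 min | 3.0 min |

    2 substrate ⇌ resting dimer, settled at all times (K1 = 83000 L mol⁻¹, ΔH1 = −31.0 kJ mol⁻¹)
    substrate + coupling partner → product (k2 = 23 L mol⁻¹ s⁻¹, Ea2 = 38.0 kJ mol⁻¹)
    coupling partner → decomposed reagent (k3 = 0.0092 s⁻¹, Ea3 = 73.0 kJ mol⁻¹)
    (constants at −20 °C)

- a species is counted by the substrate in it: one resting dimer counts as two
- two of one species on the left: rate k times its square, two consumed each time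
- the constants hold at −20 °C; other temperatures follow from the activation energies and enthalpies

- the flask that comes out highest in amount of product, in percent of the substrate charged, or "all alike" when all lie within 1.5 percentage points (ochre / violet / all alike)
- product at the end, in percent of the substrate charged, ochre
- product at the end, in percent of the substrate charged, violet

By hand, at the start 1.10% of ochre's charge is unbound, hardly any, and the rest is held as resting dimer (the resting state). I therefore neglected free substrate in the count. Let S be the share of the charge still unconverted, K the dimer constant, c the substrate concentration, k the coupling constant and d the decomposition constant. Then: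

free share = √(S / (2 K c))

Coupling partner has two roads, to product and to decomposed reagent, and they run equally fast at one value of S. I called this value s, the crossing share:

s = 2 K c × (d / k c) squared

For ochre this gives 53.1%, the crossing share: the share of the charge still unconverted at which decomposition overtakes coupling. Adding up both roads, the equivalents E used in bringing the charge down to S are:

E = (1 − S) + 2 √s (1 − √S)

Setting E to the charge of 2.00 equiv gives a ceiling on product:

√S = √((1 + √s) squared − E) − √s

Temperature comes first. Going to violet, the dimer constant falls to 22100 L mol⁻¹, while decomposition speeds up by a factor of 23 and coupling by a factor of 5.1. The crossing share rises to 281%, which is above the whole charge, whereas ochre's lies below it. The ceilings are 92.9% for ochre and 64.5% for violet.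

Time comes next. The partner's starting time constant is 45.8 s in ochre, shorter than the 3.0 min allowed, but it lengthens as free substrate falls. I therefore expected ochre a little under its ceiling. In violet it is 3.01 s, so I expected violet at its ceiling.

The feed comes last. Both roads take the coupling partner to the first power, so its concentration, and with it the feed, does not enter the count.

The forecast named ochre, with 88.7% for ochre and 64% for violet, holding that in violet, at 5 °C, “decomposition outruns coupling”. Its ochre figure stands below my ceiling.

The flasks gave 89.1% in ochre and 64.0% in violet, so ochre came out highest. Ochre still held 6.2% of its coupling partner at 3.00 min, and left until 30.0 min its product stood at 92.7%, against the 92.9% that its crossing share gave.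

By my count, at ochre's crossing share of 53.1%, clearing the whole charge takes 2.46 equiv. A neighbour flask, like ochre but with 5.00 equiv of coupling partner, was given more than that. That neighbour gave 100% product at 3.00 min, with 0% of the substrate left unbound and 15% of its own charge of coupling partner left.

The rate constants stand for no real mixture, and the outcome is calculated.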